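## Structural features

The target 24 is a 5,6-dihydro-2H-pyran-2-one (ring A: O1, C2(=O), C3=C4, C5H2, C6H). C3 carries a 4-methylpent-3-enyl chain (C1′ to C4′). C6 carries a branched chain in which the vinyl carbon C7 is bonded to C6, to the acetoxymethyl carbon C14 and, through C7=C8, to the chain C9–C13 ending in a free allylic alcohol. The only stereocentre is C6 (R); it is the lactone carbinol, it is allylic to C7=C8, and it has no neighbouring stereocentre from which it could be relayed. Three trisubstituted alkenes have fixed geometry: C3=C4 (cis through ring A), C7=C8 (C9 on the side of C14) and C11=C12 (Z, C10 cis to C13). The fragile parts are the allylic acetate on C14 (1,3 to the C6 oxygen, so it can migrate or ionise), the free Z-allylic alcohol on C13, the base-sensitive unsaturated lactone and the skipped 1,5-diene C7=C8/C11=C12. The real difficulty is the C6 configuration, the C7=C8 geometry, and telling apart the two primary allylic oxygens (acetate on O14, free hydroxyl on O13). The key step uses the fact that C7 is flanked by carbinol C6, by C8H and by the oxidised carbon C14: with C14 at the ester level this is a β-substituted Morita–Baylis–Hillman unit, so C6–C7 can come from an aldol of a propiolate-derived allenolate, and the iodine left on C8 becomes the handle for C9.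

## Logic of the disconnections

24 to 22 (through 23). The acyl–oxygen bond O1–C2 of ring A is cut and the hydroxyls on C6 and C13 go back to silyl ethers. The Z-geometry of C3=C4 in 22 holds O6 within reach of C2, so ring A should close once O6 is free. The gain is an open chain whose two ends can be built separately. The forward step must remove both silyl ethers under acidic fluoride conditions that neither cleave the C14 acetate nor let it move to O6 before the lactone has formed.

22 to 18 and 21. The C3=C4 double bond is cut. This is the most convergent cut of the open chain: the whole C3 side chain (in 21) is separated from the part that holds the stereocentre (18). The forward olefination must place C2 cis to C5 with a branched phosphonate, cold enough that the β-silyloxy aldehyde does not eliminate.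

21 to 19 and 20. The C3–C1′ bond is cut, α to phosphorus and to the ester, where a stabilised carbanion is available. Both pieces are commercial. The forward alkylation must stop at monoalkylation with an unactivated primary bromide.

18 to 16 (through 17). No skeletal bond is cut; the C4 aldehyde is traced to a primary silyl ether. C4 has to stay masked until the C14 ester has been reduced. The forward demand is removal of the primary silyl ether on O4 while the secondary one on O6 and the bulkier one on O13 stay.

16 to 14 (through 15). No skeletal bond is cut; the acetoxymethyl carbon C14 is traced to an ester carbon. Because C14 stays an ester until O13 is already silylated, the two primary allylic oxygens are told apart without any selective acylation. The forward reduction must be a clean 1,2-reduction.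

14 to 9 and 12 (through 13). The sp2–sp3 bond C8–C9 is cut. The iodine on C8 of 9 is cis to C14, so a coupling with retention puts C9 where 24 needs it. The gain is that the whole C9–C13 unit, Z-alkene included, comes from 12. The forward step needs hydroboration at the vinyl group only and a coupling faster than β-hydride elimination or isomerisation of the alkenylpalladium intermediate.

12 to 10 (through 11). No skeletal bond is cut; the vinyl group is traced to a terminal alkyne and the silyl ether to the free alcohol. 10 is commercial and already has the Z-alkene. The forward semi-hydrogenation must stop at the diene.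

9 to 3, 4 and 5 (through 8, 7 and 6). After removal of the silyl group on O6, the C6–C7 and C8–I bonds are cut in one operation. This is the strategic cut: it creates the only stereocentre, fixes the C7=C8 geometry through the position of iodine, and brings C14 in at the ester level, all from three simple components. The forward step needs face selectivity at the aldehyde, a kinetic Z-iodoalkene, and an O4 protecting group that neither binds the boron catalyst nor is cut by the iodosilane. For that reason O4 is carried as a tert-butyldimethylsilyl ether. A benzylic ether such as 4-methoxybenzyl would be exposed to cleavage by iodosilane and silyl-cation Lewis acids, and its more basic oxygen would compete with the formyl group for boron.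

3 to 1 (through 2). No skeletal bond is cut; one of two equivalent hydroxyls is silylated and the other oxidised. The forward demand is monosilylation of a symmetric diol.

## Other disconnections considered

Alternative 1: The cut removes the carbonyl carbon C2 (bonds C2–C3 and C2–O1). In the forward step zerovalent palladium inserts into the C3–I bond of the iodoalkenyl carbinol A2, carbon monoxide inserts, and the C6 hydroxyl captures the acylpalladium to give the bis-silyl lactone A1.
- In its favour: ring A, its carbonyl and its alkene arrive in one catalytic event. The C3=C4 geometry is fixed beforehand in the iodoalkene, so no Z-selective olefination and no branched phosphonate are needed; on ring construction this alternative is the better one. C14 is a silyl ether during ring closure, so no acetate sits beside a free C6 hydroxyl; that too is better.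
- Against it: the key step creates neither C6 nor the C7=C8 geometry. Both must already be in A2, together with a Z-trisubstituted iodoalkene that needs its own regio- and stereocontrolled synthesis. Carbon monoxide is a safety burden. After A1 three more steps are needed (selective cleavage of the C14 silyl ether, acetylation, cleavage of the C13 silyl ether).
- Comparison: on structure the chosen plan solves the stereocentre and the C7=C8 alkene in its key step, while this one solves only the ring. On mechanism both rest on well-understood palladium chemistry of a vinyl iodide and are equal. On step economy the alternative is probably longer because A2 carries all the stereochemical work.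

Alternative 2: The cut is C5–C6. In the forward step the silyl ketene acetal of the dioxinyl carbinol acetate A4 undergoes an Ireland–Claisen rearrangement to the dioxanyl acetic acid A3, forming C5–C6 and moving the alkene to C7=C8.
- In its favour: one pericyclic event fixes both C6 and the C7=C8 geometry by 1,3-chirality transfer, which equals the chosen key step in what it sets. The C9–C13 chain is already present, so no sp2–sp3 cross-coupling is needed; that is better. No iodosilane and no cryogenic chiral Lewis acid are used. O6 and O14 arrive tied in an acetonide, so the acetate can go on after ring A is closed and cannot migrate; that is also better.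
- Against it: the chirality is relayed, not created, so a separate asymmetric step must first set C8 in A4. The alkene partner is an enol ether locked in a six-membered ring, where the chair preference that the transfer relies on is less secure. The enol ether and ketal are acid-sensitive. After A3 the acid must be brought to the aldehyde level before the C3 chain and ring A can be built.
- Comparison: on structure it is equal for C6/C7=C8 and better for C9–C13. On mechanism the chosen step is catalyst-controlled, while this one depends on substrate geometry. On step economy it is longer (asymmetric synthesis of A4, two oxidation-level changes, acetonide removal).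

Alternative 3: The cut is C1′–C2′ in the C3 side chain. In the forward step the allyl vinyl ether in the 3-methylene-4-vinyloxy lactone A6 rearranges on heating to the 3-(3-oxopropyl) lactone A5, moving the alkene into ring A.
- In its favour: the C3 side-chain bond and the endocyclic alkene are made in one reagent-free step. The C4 stereocentre is traceless. No alkylated phosphonate and no E/Z question arise because ring A enforces the geometry; on the C3 chain this is the better plan. A5 is one Wittig olefination from the 4-methylpent-3-enyl chain.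
- Against it: it solves the easier half. C6 and C7=C8 must already be present in A6 and need their own stereo-defining sequence. A6 must be made by vinylation of a β-hydroxy-α-methylene lactone, and the molecule must be heated although it has a 1,5-diene (Cope pathway) and an allylic acetate. The later non-stabilised ylide would meet an acetate and an unsaturated lactone.
- Comparison: on structure the chosen plan addresses the stereocentre directly. On mechanism the thermal rearrangement is simpler and needs no catalyst. On step economy it is equal or better for the C3 chain alone, but longer overall.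

Key step: step 3

Remark on the chemistry (assumption): the sense of induction in step 3 is taken from the usual binding model of this catalyst class, in which the (S)-prolinol-derived oxazaborolidinium leaves the Si face of an unbranched aldehyde open. If the opposite sense applies, the (R)-prolinol-derived catalyst is used and nothing else changes.

## Route

Step 1
Reactants: 1 propane-1,3-diol
Product: 2 3-{[tert-butyl(dimethyl)silyl]oxy}propan-1-ol
Conditions: NaH (1.0 equiv), THF, 0 °C to rt; then TBSCl (1.0 equiv), rt
Reagents that add atoms: tert-butyl(chloro)dimethylsilane (TBSCl), CC(C)(C)[Si](C)(C)Cl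
Why: One equivalent of NaH gives the sparingly soluble monosodium alkoxide, which is silylated as it dissolves (O-silylation of an alkoxide), so monosilylation of the symmetric diol is favoured.

Step 2
Reactants: 2 3-{[tert-butyl(dimethyl)silyl]oxy}propan-1-ol
Product: 3 3-{[tert-butyl(dimethyl)silyl]oxy}propanal
Conditions: PhI(OAc)2 (1.1 equiv), 2,2,6,6-tetramethylpiperidin-1-oxyl (10 mol %), CH2Cl2, rt
Reagents that add atoms: none
Why: Nitroxyl-catalysed oxoammonium oxidation stops at the aldehyde and runs without base, so the β-silyloxy aldehyde is not exposed to conditions that cause elimination.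

Step 3
Reactants: 3 3-{[tert-butyl(dimethyl)silyl]oxy}propanal; 4 ethyl propiolate; 5 iodotrimethylsilane
Product: 8 ethyl (2Z)-2-[(1R)-3-{[tert-butyl(dimethyl)silyl]oxy}-1-hydroxypropyl]-3-iodoprop-2-enoate, via silyl allenolate 6 (not isolated), via trimethylsilyl ether 7 (not isolated)
Conditions: (3aS)-1-(2-methylphenyl)-3,3-diphenyltetrahydro-1H,3H-pyrrolo[1,2-c][1,3,2]oxazaborole protonated with (CF3SO2)2NH (20 mol %), 4 (1.6 equiv), 5 (1.4 equiv, added slowly), CH2Cl2, −78 °C; cold quench, then 0.5 M HCl, THF, 0 °C
Reagents that add atoms: none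
Why: Iodide from 5 adds to the β-carbon of 4 (the future C8) while silicon takes the carbonyl oxygen, which gives the silyl allenolate 6. Aldehyde 3 binds through its carbonyl oxygen to the boron of the cationic oxazaborolidinium, its formyl hydrogen held by the ring oxygen, so that an aryl group of the diarylcarbinol unit covers the Re face. The central carbon of 6 attacks the open Si face in a Mukaiyama-type aldol, forming C6–C7 and setting C6 as R under catalyst control; the closest known reaction type is the oxazaborolidinium-catalysed coupling of aldehydes, propiolates and iodosilanes to (Z)-β-iodo Morita–Baylis–Hillman esters. The nucleophilic π-orbital of 6 lies in the plane of the H and I on C8, so the aldehyde approaches past the small hydrogen and iodine ends up trans to C6 and cis to the ester carbon C14 (Z); −78 °C keeps this kinetic geometry. Silyl transfer to the aldolate oxygen gives 7 and frees the catalyst, and dilute acid then removes only the trimethylsilyl group. No ring is closed. The step needs the catalysed path to outrun the achiral silyl-Lewis-acid path (low temperature, slow addition of 5, excess of 4 so that no free iodosilane remains) and a side chain that neither binds boron nor is cut by iodosilane, which the bulky, weakly basic silyl ether on O4 provides.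

Step 4
Reactants: 8 ethyl (2Z)-2-[(1R)-3-{[tert-butyl(dimethyl)silyl]oxy}-1-hydroxypropyl]-3-iodoprop-2-enoate
Product: 9 ethyl (2Z)-2-[(1R)-1,3-bis{[tert-butyl(dimethyl)silyl]oxy}propyl]-3-iodoprop-2-enoate
Conditions: TBSOTf (1.2 equiv), 2,6-lutidine, CH2Cl2, −78 to 0 °C
Reagents that add atoms: tert-butyldimethylsilyl trifluoromethanesulfonate (TBSOTf), CC(C)(C)[Si](C)(C)OS(=O)(=O)C(F)(F)F
Why: A silyl triflate with a hindered pyridine base silylates the secondary allylic hydroxyl at low temperature (O-silylation), where the β-iodoacrylate neither isomerises nor suffers conjugate addition; the stereocentre is not touched.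

Step 5
Reactants: 10 (2Z)-3-methylpent-2-en-4-yn-1-ol
Product: 11 tert-butyl{[(2Z)-3-methylpent-2-en-4-yn-1-yl]oxy}diphenylsilane
Conditions: TBDPSCl, imidazole, CH2Cl2, 0 °C to rt
Reagents that add atoms: tert-butyl(chloro)diphenylsilane (TBDPSCl), CC(C)(C)[Si](Cl)(c1ccccc1)c1ccccc1
Why: Imidazole-promoted O-silylation of a primary alcohol; the tert-butyldiphenylsilyl ether is chosen because it outlasts the later selective cleavage of a primary tert-butyldimethylsilyl ether.

Step 6
Reactants: 11 tert-butyl{[(2Z)-3-methylpent-2-en-4-yn-1-yl]oxy}diphenylsilane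
Product: 12 tert-butyl{[(2Z)-3-methylpenta-2,4-dien-1-yl]oxy}diphenylsilane
Conditions: H2 (1 atm), Pd/CaCO3 poisoned with Pb(OAc)2, quinoline, hexane/EtOAc, rt, stopped after 1 equiv of H2
Reagents that add atoms: none
Why: Semi-hydrogenation over poisoned palladium adds one equivalent of H2 to the terminal alkyne and stops at the vinyl group; the trisubstituted alkene is not reduced and keeps its Z-geometry.

Step 7
Reactants: 12 tert-butyl{[(2Z)-3-methylpenta-2,4-dien-1-yl]oxy}diphenylsilane; 9 ethyl (2Z)-2-[(1R)-1,3-bis{[tert-butyl(dimethyl)silyl]oxy}propyl]-3-iodoprop-2-enoate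
Product: 14 ethyl (2Z,6Z)-2-[(1R)-1,3-bis{[tert-butyl(dimethyl)silyl]oxy}propyl]-8-{[tert-butyl(diphenyl)silyl]oxy}-6-methylocta-2,6-dienoate, via B-alkyl-9-borabicyclo[3.3.1]nonane 13 (not isolated)
Conditions: 12 (1.4 equiv), 9-borabicyclo[3.3.1]nonane (9-BBN-H), THF, 0 °C to rt; then 9, Pd(dppf)Cl2·CH2Cl2 (5 mol %; dppf = 1,1′-bis(diphenylphosphino)ferrocene), AsPh3 (10 mol %), Cs2CO3, H2O, DMF, rt
Reagents that add atoms: none
Why: 9-BBN-H places boron on the terminal carbon of the vinyl group of 12 (anti-Markovnikov hydroboration), the trisubstituted alkene being far slower; in the B-alkyl Suzuki–Miyaura coupling zerovalent palladium inserts into the C8–I bond of 9 with retention, the base-activated borane transfers its primary alkyl group, and the wide-bite-angle dppf ligand makes reductive elimination faster than β-hydride elimination. C9 therefore replaces iodine cis to the ester carbon C14, which is the C7=C8 geometry of 24; the C6 stereocentre is not involved.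

Step 8
Reactants: 14 ethyl (2Z,6Z)-2-[(1R)-1,3-bis{[tert-butyl(dimethyl)silyl]oxy}propyl]-8-{[tert-butyl(diphenyl)silyl]oxy}-6-methylocta-2,6-dienoate
Product: 15 (2E,6Z)-2-[(1R)-1,3-bis{[tert-butyl(dimethyl)silyl]oxy}propyl]-8-{[tert-butyl(diphenyl)silyl]oxy}-6-methylocta-2,6-dien-1-ol
Conditions: iBu2AlH (2.5 equiv), CH2Cl2, −78 °C; aqueous potassium sodium tartrate
Reagents that add atoms: none
Why: iBu2AlH reduces the conjugated ester by 1,2-hydride addition to the allylic alcohol at low temperature without conjugate reduction; silyl ethers and alkenes are inert (the E descriptor reflects only the changed priority of C14).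

Step 9
Reactants: 15 (2E,6Z)-2-[(1R)-1,3-bis{[tert-butyl(dimethyl)silyl]oxy}propyl]-8-{[tert-butyl(diphenyl)silyl]oxy}-6-methylocta-2,6-dien-1-ol
Product: 16 (2E,6Z)-2-[(1R)-1,3-bis{[tert-butyl(dimethyl)silyl]oxy}propyl]-8-{[tert-butyl(diphenyl)silyl]oxy}-6-methylocta-2,6-dien-1-yl acetate
Conditions: Ac2O, pyridine, 4-(dimethylamino)pyridine (5 mol %), CH2Cl2, 0 °C to rt
Reagents that add atoms: acetic anhydride (Ac2O), CC(=O)OC(C)=O
Why: Nucleophilic acyl-transfer catalysis acetylates the only free hydroxyl; O14 is thereby distinguished from O13, which is still a silyl ether.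

Step 10
Reactants: 16 (2E,6Z)-2-[(1R)-1,3-bis{[tert-butyl(dimethyl)silyl]oxy}propyl]-8-{[tert-butyl(diphenyl)silyl]oxy}-6-methylocta-2,6-dien-1-yl acetate
Product: 17 (2E,6Z)-2-[(1R)-1-{[tert-butyl(dimethyl)silyl]oxy}-3-hydroxypropyl]-8-{[tert-butyl(diphenyl)silyl]oxy}-6-methylocta-2,6-dien-1-yl acetate
Conditions: HF·pyridine, pyridine, THF, 0 °C, monitored
Reagents that add atoms: none
Why: Buffered acidic fluoride cleaves silyl ethers in the order of steric access (selective desilylation), so the primary ether on O4 goes before the secondary one on O6, shielded by C7 and its substituents, and before the tert-butyldiphenylsilyl ether on O13; the acetate is stable to these conditions.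

Step 11
Reactants: 17 (2E,6Z)-2-[(1R)-1-{[tert-butyl(dimethyl)silyl]oxy}-3-hydroxypropyl]-8-{[tert-butyl(diphenyl)silyl]oxy}-6-methylocta-2,6-dien-1-yl acetate
Product: 18 (2E,6Z)-2-[(1R)-1-{[tert-butyl(dimethyl)silyl]oxy}-3-oxopropyl]-8-{[tert-butyl(diphenyl)silyl]oxy}-6-methylocta-2,6-dien-1-yl acetate
Conditions: Dess–Martin periodinane, NaHCO3, CH2Cl2, 0 °C to rt
Reagents that add atoms: none
Why: Dess–Martin oxidation under bicarbonate buffer gives the aldehyde without acid or strong base, so the β-silyloxy aldehyde does not eliminate and the allylic acetate is untouched.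

Step 12
Reactants: 19 methyl bis(2,2,2-trifluoroethyl)phosphonoacetate; 20 5-bromo-2-methylpent-2-ene
Product: 21 methyl 2-[bis(2,2,2-trifluoroethoxy)phosphoryl]-6-methylhept-5-enoate (racemic)
Conditions: 19 (1.2 equiv), NaH, THF, 0 °C; then 20, Bu4NI (0.2 equiv), 60 °C
Reagents that add atoms: none
Why: The sodium salt of the phosphonoacetate is C-alkylated by the primary bromide (SN2 alkylation of a stabilised carbanion), iodide exchange speeding the displacement; the product is more hindered and less acidic, which disfavours a second alkylation, and its new stereocentre is lost in step 13.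

Step 13
Reactants: 21 methyl 2-[bis(2,2,2-trifluoroethoxy)phosphoryl]-6-methylhept-5-enoate; 18 (2E,6Z)-2-[(1R)-1-{[tert-butyl(dimethyl)silyl]oxy}-3-oxopropyl]-8-{[tert-butyl(diphenyl)silyl]oxy}-6-methylocta-2,6-dien-1-yl acetate
Product: 22 methyl (2Z,5R,6E,10Z)-6-(acetoxymethyl)-5-{[tert-butyl(dimethyl)silyl]oxy}-12-{[tert-butyl(diphenyl)silyl]oxy}-10-methyl-2-(4-methylpent-3-en-1-yl)dodeca-2,6,10-trienoate
Conditions: 21 (1.3 equiv), KN(SiMe3)2, 18-crown-6, THF, −78 °C; then 18, −78 °C
Reagents that add atoms: none
Why: Still–Gennari olefination: with electron-poor trifluoroethyl phosphonate esters and a crown-ether-separated potassium ion the first adduct eliminates faster than it equilibrates, which puts the ester carbon C2 cis to C5 (Z); at −78 °C the phosphonate anion does not bring about β-elimination in the aldehyde and does not attack the acetate.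

Step 14
Reactants: 22 methyl (2Z,5R,6E,10Z)-6-(acetoxymethyl)-5-{[tert-butyl(dimethyl)silyl]oxy}-12-{[tert-butyl(diphenyl)silyl]oxy}-10-methyl-2-(4-methylpent-3-en-1-yl)dodeca-2,6,10-trienoate
Product: 24 [(2E,6Z)-8-hydroxy-6-methyl-2-[(2R)-5-(4-methylpent-3-en-1-yl)-6-oxo-3,6-dihydro-2H-pyran-2-yl]octa-2,6-dien-1-yl] acetate, via dihydroxy ester 23 (not isolated)
Conditions: HF·pyridine, pyridine, THF, 0 °C to rt; then pyridinium p-toluenesulfonate (10 mol %), CH2Cl2, rt
Reagents that add atoms: none
Why: HF·pyridine removes both silyl ethers; in 23 the Z-alkene C3=C4 holds the C6 hydroxyl next to the ester, and acid-catalysed transesterification closes the six-membered lactone (lactonisation), completed by the pyridinium salt. The mildly acidic medium disfavours 1,3-migration of the acetyl group from O14 to O6, and the C6–O bond is never broken, so the R configuration is kept.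

## Compound list

1 | propane-1,3-diol | OCCCO | starting material
2 | 3-{[tert-butyl(dimethyl)silyl]oxy}propan-1-ol | OCCCO[Si](C)(C)C(C)(C)C | intermediate
3 | 3-{[tert-butyl(dimethyl)silyl]oxy}propanal | O=CCCO[Si](C)(C)C(C)(C)C | intermediate
4 | ethyl propiolate | C#CC(=O)OCC | starting material
5 | iodotrimethylsilane | C[Si](C)(C)I | starting material
6 | 1-ethoxy-3-iodo-1-[(trimethylsilyl)oxy]propa-1,2-diene (silyl allenolate) | CCOC(O[Si](C)(C)C)=C=CI | intermediate (not isolated)
7 | ethyl (2Z)-2-[(1R)-3-{[tert-butyl(dimethyl)silyl]oxy}-1-[(trimethylsilyl)oxy]propyl]-3-iodoprop-2-enoate | CCOC(=O)/C(=C\I)[C@H](O[Si](C)(C)C)CCO[Si](C)(C)C(C)(C)C | intermediate (not isolated)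
8 | ethyl (2Z)-2-[(1R)-3-{[tert-butyl(dimethyl)silyl]oxy}-1-hydroxypropyl]-3-iodoprop-2-enoate | CCOC(=O)/C(=C\I)[C@H](O)CCO[Si](C)(C)C(C)(C)C | intermediate
9 | ethyl (2Z)-2-[(1R)-1,3-bis{[tert-butyl(dimethyl)silyl]oxy}propyl]-3-iodoprop-2-enoate | CCOC(=O)/C(=C\I)[C@H](O[Si](C)(C)C(C)(C)C)CCO[Si](C)(C)C(C)(C)C | intermediate
10 | (2Z)-3-methylpent-2-en-4-yn-1-ol | C#C/C(C)=C\CO | starting material
11 | tert-butyl{[(2Z)-3-methylpent-2-en-4-yn-1-yl]oxy}diphenylsilane | C#C/C(C)=C\CO[Si](c1ccccc1)(c1ccccc1)C(C)(C)C | intermediate
12 | tert-butyl{[(2Z)-3-methylpenta-2,4-dien-1-yl]oxy}diphenylsilane | C=C/C(C)=C\CO[Si](c1ccccc1)(c1ccccc1)C(C)(C)C | intermediate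
13 | 9-[(3Z)-5-{[tert-butyl(diphenyl)silyl]oxy}-3-methylpent-3-en-1-yl]-9-borabicyclo[3.3.1]nonane | CC(C)(C)[Si](OC/C=C(C)\CCB1C2CCCC1CCC2)(c1ccccc1)c1ccccc1 | intermediate (not isolated)
14 | ethyl (2Z,6Z)-2-[(1R)-1,3-bis{[tert-butyl(dimethyl)silyl]oxy}propyl]-8-{[tert-butyl(diphenyl)silyl]oxy}-6-methylocta-2,6-dienoate | CCOC(=O)/C(=C\CC/C(C)=C\CO[Si](c1ccccc1)(c1ccccc1)C(C)(C)C)[C@H](O[Si](C)(C)C(C)(C)C)CCO[Si](C)(C)C(C)(C)C | intermediate
15 | (2E,6Z)-2-[(1R)-1,3-bis{[tert-butyl(dimethyl)silyl]oxy}propyl]-8-{[tert-butyl(diphenyl)silyl]oxy}-6-methylocta-2,6-dien-1-ol | OC/C(=C\CC/C(C)=C\CO[Si](c1ccccc1)(c1ccccc1)C(C)(C)C)[C@H](O[Si](C)(C)C(C)(C)C)CCO[Si](C)(C)C(C)(C)C | intermediate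
16 | (2E,6Z)-2-[(1R)-1,3-bis{[tert-butyl(dimethyl)silyl]oxy}propyl]-8-{[tert-butyl(diphenyl)silyl]oxy}-6-methylocta-2,6-dien-1-yl acetate | CC(=O)OC/C(=C\CC/C(C)=C\CO[Si](c1ccccc1)(c1ccccc1)C(C)(C)C)[C@H](O[Si](C)(C)C(C)(C)C)CCO[Si](C)(C)C(C)(C)C | intermediate
17 | (2E,6Z)-2-[(1R)-1-{[tert-butyl(dimethyl)silyl]oxy}-3-hydroxypropyl]-8-{[tert-butyl(diphenyl)silyl]oxy}-6-methylocta-2,6-dien-1-yl acetate | CC(=O)OC/C(=C\CC/C(C)=C\CO[Si](c1ccccc1)(c1ccccc1)C(C)(C)C)[C@H](O[Si](C)(C)C(C)(C)C)CCO | intermediate
18 | (2E,6Z)-2-[(1R)-1-{[tert-butyl(dimethyl)silyl]oxy}-3-oxopropyl]-8-{[tert-butyl(diphenyl)silyl]oxy}-6-methylocta-2,6-dien-1-yl acetate | CC(=O)OC/C(=C\CC/C(C)=C\CO[Si](c1ccccc1)(c1ccccc1)C(C)(C)C)[C@H](O[Si](C)(C)C(C)(C)C)CC=O | intermediate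
19 | methyl bis(2,2,2-trifluoroethyl)phosphonoacetate | COC(=O)CP(=O)(OCC(F)(F)F)OCC(F)(F)F | starting material
20 | 5-bromo-2-methylpent-2-ene | CC(C)=CCCBr | starting material
21 | methyl 2-[bis(2,2,2-trifluoroethoxy)phosphoryl]-6-methylhept-5-enoate (racemic) | COC(=O)C(CCC=C(C)C)P(=O)(OCC(F)(F)F)OCC(F)(F)F | intermediate
22 | methyl (2Z,5R,6E,10Z)-6-(acetoxymethyl)-5-{[tert-butyl(dimethyl)silyl]oxy}-12-{[tert-butyl(diphenyl)silyl]oxy}-10-methyl-2-(4-methylpent-3-en-1-yl)dodeca-2,6,10-trienoate | COC(=O)/C(CCC=C(C)C)=C\C[C@@H](O[Si](C)(C)C(C)(C)C)/C(COC(C)=O)=C/CC/C(C)=C\CO[Si](c1ccccc1)(c1ccccc1)C(C)(C)C | intermediate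
23 | methyl (2Z,5R,6E,10Z)-6-(acetoxymethyl)-5,12-dihydroxy-10-methyl-2-(4-methylpent-3-en-1-yl)dodeca-2,6,10-trienoate | COC(=O)/C(CCC=C(C)C)=C\C[C@@H](O)/C(COC(C)=O)=C/CC/C(C)=C\CO | intermediate (not isolated)
24 | [(2E,6Z)-8-hydroxy-6-methyl-2-[(2R)-5-(4-methylpent-3-en-1-yl)-6-oxo-3,6-dihydro-2H-pyran-2-yl]octa-2,6-dien-1-yl] acetate | CC(=O)OC/C(=C\CC/C(C)=C\CO)[C@H]1CC=C(CCC=C(C)C)C(=O)O1 | target

## Step count and least certain steps

Total step count: 14. Longest linear sequence: 11 steps (steps 1, 2, 3, 4, 7, 8, 9, 10, 11, 13, 14); steps 5–6 and step 12 are side branches.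

Step 3 (key step). Most likely to go wrong: loss of enantioselectivity through an uncatalysed aldol promoted by achiral silyl Lewis acids, and partial loss of the Z-geometry by iodide addition–elimination if the mixture warms before the quench. Fallback: the stereocentre is set by ketone reduction instead of by the aldol. Setting out from 3 and 4, coupling in the presence of MgI2 (CH2Cl2, 0 °C) should give racemic ethyl (2Z)-2-(3-{[tert-butyl(dimethyl)silyl]oxy}-1-hydroxypropyl)-3-iodoprop-2-enoate F1. Buffered Dess–Martin oxidation at 0 °C gives ethyl (2Z)-5-{[tert-butyl(dimethyl)silyl]oxy}-2-(iodomethylidene)-3-oxopentanoate F2, which is used at once. Corey–Bakshi–Shibata reduction with (3aS)-1-methyl-3,3-diphenyltetrahydro-1H,3H-pyrrolo[1,2-c][1,3,2]oxazaborole and catecholborane at −78 °C, the branched alkenyl group acting as the large substituent, should return to the route at 8.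

Step 7. Most likely to go wrong: β-hydride elimination from the homoallylic alkylpalladium intermediate (which would re-form a conjugated diene), slow transmetalation with protodeboronation, or hydroboration not confined to the vinyl group. Fallback: transmetalation from zinc under base-free conditions, with a purifiable C9–C13 fragment. Setting out from 12, hydroboration with 9-BBN-H followed by NaOH/H2O2 gives (3Z)-5-{[tert-butyl(diphenyl)silyl]oxy}-3-methylpent-3-en-1-ol F3. I2, PPh3 and imidazole convert it into tert-butyl{[(2Z)-5-iodo-3-methylpent-2-en-1-yl]oxy}diphenylsilane F4. Zinc insertion (Zn dust, LiCl, THF) gives [(3Z)-5-{[tert-butyl(diphenyl)silyl]oxy}-3-methylpent-3-en-1-yl]zinc iodide F5, and Negishi coupling with 9 (Pd(PPh3)4, THF, rt) returns to the route at 14.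

Step 12. Most likely to go wrong: the anion of the electron-poor phosphonate is a weak nucleophile, so substitution on an unactivated bromide is slow and elimination of HBr from 20, dialkylation and exchange of trifluoroethoxy groups at phosphorus compete. Fallback: the C3–C1′ bond is made on a phosphonate without fluoroalkyl groups, which are introduced afterwards. Setting out from 20, alkylation of the sodium salt of trimethyl phosphonoacetate (NaH, THF, Bu4NI, 60 °C) gives methyl 2-(dimethoxyphosphoryl)-6-methylhept-5-enoate F6. Me3SiBr gives methyl 2-{bis[(trimethylsilyl)oxy]phosphoryl}-6-methylhept-5-enoate F7, and (COCl)2 with catalytic DMF gives methyl 2-(dichlorophosphoryl)-6-methylhept-5-enoate F8. 2,2,2-Trifluoroethanol and pyridine then return to the route at 21.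

Step 14. Most likely to go wrong: migration of the acetyl group from O14 to the freed O6 before ring A closes, incomplete lactonisation, or long exposure to acid because the tert-butyldiphenylsilyl ether is slow to leave. Fallback: the acetate is put on only after ring A is closed. Setting out from 22, K2CO3 in MeOH (0 °C) removes the acetyl group to give methyl (2Z,5R,6E,10Z)-5-{[tert-butyl(dimethyl)silyl]oxy}-12-{[tert-butyl(diphenyl)silyl]oxy}-6-(hydroxymethyl)-10-methyl-2-(4-methylpent-3-en-1-yl)dodeca-2,6,10-trienoate F9. (+)-Camphor-10-sulfonic acid in MeOH/CH2Cl2 (0 °C to rt) cleaves only the secondary silyl ether and closes the lactone to give (6R)-6-[(2E,6Z)-8-{[tert-butyl(diphenyl)silyl]oxy}-1-hydroxy-6-methylocta-2,6-dien-2-yl]-3-(4-methylpent-3-en-1-yl)-5,6-dihydro-2H-pyran-2-one F10. Ac2O and pyridine give [(2E,6Z)-8-{[tert-butyl(diphenyl)silyl]oxy}-6-methyl-2-[(2R)-5-(4-methylpent-3-en-1-yl)-6-oxo-3,6-dihydro-2H-pyran-2-yl]octa-2,6-dien-1-yl] acetate F11, and HF·pyridine in THF returns to the route at 24.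

## Further compounds

F1 | step 3 | ethyl (2Z)-2-(3-{[tert-butyl(dimethyl)silyl]oxy}-1-hydroxypropyl)-3-iodoprop-2-enoate (racemic) | CCOC(=O)/C(=C\I)C(O)CCO[Si](C)(C)C(C)(C)C
F2 | step 3 | ethyl (2Z)-5-{[tert-butyl(dimethyl)silyl]oxy}-2-(iodomethylidene)-3-oxopentanoate | CCOC(=O)/C(=C\I)C(=O)CCO[Si](C)(C)C(C)(C)C
F3 | step 7 | (3Z)-5-{[tert-butyl(diphenyl)silyl]oxy}-3-methylpent-3-en-1-ol | OCC/C(C)=C\CO[Si](c1ccccc1)(c1ccccc1)C(C)(C)C
F4 | step 7 | tert-butyl{[(2Z)-5-iodo-3-methylpent-2-en-1-yl]oxy}diphenylsilane | ICC/C(C)=C\CO[Si](c1ccccc1)(c1ccccc1)C(C)(C)C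
F5 | step 7 | [(3Z)-5-{[tert-butyl(diphenyl)silyl]oxy}-3-methylpent-3-en-1-yl]zinc iodide | I[Zn]CC/C(C)=C\CO[Si](c1ccccc1)(c1ccccc1)C(C)(C)C
F6 | step 12 | methyl 2-(dimethoxyphosphoryl)-6-methylhept-5-enoate (racemic) | COC(=O)C(CCC=C(C)C)P(=O)(OC)OC
F7 | step 12 | methyl 2-{bis[(trimethylsilyl)oxy]phosphoryl}-6-methylhept-5-enoate (racemic) | COC(=O)C(CCC=C(C)C)P(=O)(O[Si](C)(C)C)O[Si](C)(C)C
F8 | step 12 | methyl 2-(dichlorophosphoryl)-6-methylhept-5-enoate (racemic) | COC(=O)C(CCC=C(C)C)P(=O)(Cl)Cl
F9 | step 14 | methyl (2Z,5R,6E,10Z)-5-{[tert-butyl(dimethyl)silyl]oxy}-12-{[tert-butyl(diphenyl)silyl]oxy}-6-(hydroxymethyl)-10-methyl-2-(4-methylpent-3-en-1-yl)dodeca-2,6,10-trienoate | COC(=O)/C(CCC=C(C)C)=C\C[C@@H](O[Si](C)(C)C(C)(C)C)/C(CO)=C/CC/C(C)=C\CO[Si](c1ccccc1)(c1ccccc1)C(C)(C)C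
F10 | step 14 | (6R)-6-[(2E,6Z)-8-{[tert-butyl(diphenyl)silyl]oxy}-1-hydroxy-6-methylocta-2,6-dien-2-yl]-3-(4-methylpent-3-en-1-yl)-5,6-dihydro-2H-pyran-2-one | OC/C(=C\CC/C(C)=C\CO[Si](c1ccccc1)(c1ccccc1)C(C)(C)C)[C@H]1CC=C(CCC=C(C)C)C(=O)O1
F11 | step 14 | [(2E,6Z)-8-{[tert-butyl(diphenyl)silyl]oxy}-6-methyl-2-[(2R)-5-(4-methylpent-3-en-1-yl)-6-oxo-3,6-dihydro-2H-pyran-2-yl]octa-2,6-dien-1-yl] acetate | CC(=O)OC/C(=C\CC/C(C)=C\CO[Si](c1ccccc1)(c1ccccc1)C(C)(C)C)[C@H]1CC=C(CCC=C(C)C)C(=O)O1
A1 | alternative 1 | (6R)-6-[(2E,6Z)-1-{[tert-butyl(dimethyl)silyl]oxy}-8-{[tert-butyl(diphenyl)silyl]oxy}-6-methylocta-2,6-dien-2-yl]-3-(4-methylpent-3-en-1-yl)-5,6-dihydro-2H-pyran-2-one | CC(C)(C)[Si](C)(C)OC/C(=C\CC/C(C)=C\CO[Si](c1ccccc1)(c1ccccc1)C(C)(C)C)[C@H]1CC=C(CCC=C(C)C)C(=O)O1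
A2 | alternative 1 | (2Z,6E,8R,10Z)-1-{[tert-butyl(diphenyl)silyl]oxy}-7-({[tert-butyl(dimethyl)silyl]oxy}methyl)-11-iodo-3,15-dimethylhexadeca-2,6,10,14-tetraen-8-ol | CC(C)(C)[Si](C)(C)OC/C(=C\CC/C(C)=C\CO[Si](c1ccccc1)(c1ccccc1)C(C)(C)C)[C@H](O)C/C=C(I)/CCC=C(C)C
A3 | alternative 2 | 2-[(4R,5E)-5-[(4Z)-6-{[tert-butyl(diphenyl)silyl]oxy}-4-methylhex-4-en-1-ylidene]-2,2-dimethyl-1,3-dioxan-4-yl]acetic acid | OC(=O)C[C@H]1OC(C)(C)OC/C1=C\CC/C(C)=C\CO[Si](c2ccccc2)(c2ccccc2)C(C)(C)C
A4 | alternative 2 | (1R,4Z)-6-{[tert-butyl(diphenyl)silyl]oxy}-1-(2,2-dimethyl-4H-1,3-dioxin-5-yl)-4-methylhex-4-en-1-yl acetate | CC(=O)O[C@H](CC/C(C)=C\CO[Si](c1ccccc1)(c1ccccc1)C(C)(C)C)C1=COC(C)(C)OC1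
A5 | alternative 3 | [(2E,6Z)-8-{[tert-butyl(diphenyl)silyl]oxy}-6-methyl-2-[(2R)-6-oxo-5-(3-oxopropyl)-3,6-dihydro-2H-pyran-2-yl]octa-2,6-dien-1-yl] acetate | O=CCCC1=CC[C@H](/C(COC(C)=O)=C/CC/C(C)=C\CO[Si](c2ccccc2)(c2ccccc2)C(C)(C)C)OC1=O
A6 | alternative 3 | [(2E,6Z)-8-{[tert-butyl(diphenyl)silyl]oxy}-2-[(2R)-4-(ethenyloxy)-5-methylidene-6-oxotetrahydro-2H-pyran-2-yl]-6-methylocta-2,6-dien-1-yl] acetate (configuration at the vinyloxy carbon not defined) | C=COC1C[C@H](/C(COC(C)=O)=C/CC/C(C)=C\CO[Si](c2ccccc2)(c2ccccc2)C(C)(C)C)OC(=O)C1=C
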